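**Plan**

1. Numbering (biogenetic): the oxepane O bridges C2(Me2) and C7; C3 bears OH; C6 carries the angular methyl; C10 is the (Me)(OH) carbon; C11 carries the C12–C13 linker; the seven-membered ring is C14, C15, C16, C17, C18, C22, C23(Me2) with the C15–C16 epoxide; the cyclopentane is C18–C22 with C19(Me)(OH).
2. Retrosynthesis: remove the epoxide (C15=C16) and the C10 methyl (C10 ketone), then open oxepane and cyclohexane together (O–C2 and C6–C11) to an acyclic 2,3:6,7-diepoxide whose C10 is a silyl enol ether; cut C11–C12 (aldol) into diepoxy-geranylacetone and a hydroazulenyl acetaldehyde.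
3. The hydroazulene comes from a cis-hydrindanone by insertion of C16 (one-carbon ring expansion); its six-membered ring from RCM (C14=C23), conjugate methylation (C23) and aldol/hydrogenation at C14; its cyclopentane from a Pd enyne cycloisomerisation (C18–C22) of a geraniol-derived ynoate.
4. Forward ring order: cyclopentane, cyclohexenone, cycloheptanone, cycloheptene; fragment union; oxepane and cyclohexanone in one step; C10 carbinol; epoxide.
5. Stereochemistry: C19 from Sharpless epoxidation (D-tartrate), relayed by substrate control to C22, C18, C14 and the epoxide face; C3, C6, C7 from Shi epoxidation, relayed stereospecifically to the trans ring fusion, C11 and C10.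
6. Enabling feature: the ring O joins C2 and C7, C3 bears OH, and quaternary C6 is bonded to C11, which is α to the C10 carbinol. This is the imprint of a head-to-tail opened 1,5-diepoxide terminated by an enol carbon, so the aldol that unites the halves also supplies, after 1,4-hydrosilylation, the regiodefined enol silane that ends the cascade.

Key step: step 20

Remark: 13, 14, 26 and 27 are carried as mixtures at aldol/carbinol centres that are destroyed in the next operation; their SMILES leave these centres undefined.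
Remark: the face selectivities in steps 5, 6, 11 and 22 are expectations from conformational arguments, not established facts; the fallbacks for steps 11 and 22 deliver the opposite face.

**Route**

Step 1
Reactants: 1 geraniol
Product: 2 (2R,3R)-2,3-epoxygeraniol
Conditions: Ti(OiPr)4 (5 mol%), D-(−)-diethyl tartrate (6 mol%), t-BuOOH, 4 Å MS, CH2Cl2, −20 °C
Reagents that add atoms: tert-butyl hydroperoxide (CC(C)(C)OO)
Why: Sharpless asymmetric epoxidation of the allylic alcohol, in which the D-tartrate catalyst delivers oxygen to the face that gives the (2R,3R)-oxirane and so fixes the future C19 carbinol centre.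

Step 2
Reactants: 2 (2R,3R)-2,3-epoxygeraniol
Product: 3 epoxygeranyl chloride
Conditions: PPh3, CCl4, NaHCO3, reflux
Reagents that add atoms: carbon tetrachloride (ClC(Cl)(Cl)Cl)
Why: Appel chlorination of the primary alcohol under neutral conditions leaves the trisubstituted oxirane and both stereocentres untouched.

Step 3
Reactants: 3 epoxygeranyl chloride
Product: 5 methyl (4R)-4-hydroxy-4,8-dimethylnon-7-en-2-ynoate, via dilithium alkynyl alkoxide 4 (not isolated)
Conditions: n-BuLi (3.1 equiv), THF, −40 to −20 °C; then ClCO2Me (1.0 equiv), −78 °C; aq. NH4Cl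
Reagents that add atoms: methyl chloroformate (COC(=O)Cl)
Why: base-induced fragmentation of the 2,3-epoxy chloride (α-deprotonation, oxirane opening, dehydrochlorination) gives the acetylide/alkoxide with retention at the carbinol carbon C19, and the acetylide is C-acylated in preference to the hindered tertiary alkoxide.

Step 4
Reactants: 5 methyl (4R)-4-hydroxy-4,8-dimethylnon-7-en-2-ynoate
Product: 6 methyl (4R)-4,8-dimethyl-4-(triethylsilyloxy)non-7-en-2-ynoate
Conditions: TESOTf, 2,6-lutidine, CH2Cl2, −78 to 0 °C
Reagents that add atoms: triethylsilyl trifluoromethanesulfonate (CC[Si](CC)(CC)OS(=O)(=O)C(F)(F)F)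
Why: silylation of the tertiary alcohol with a silyl triflate and a hindered base gives an ether that should survive every step up to the final fluoride treatment.

Step 5
Reactants: 6 methyl (4R)-4,8-dimethyl-4-(triethylsilyloxy)non-7-en-2-ynoate
Product: 7 methyl (2Z)-2-[(2R,5S)-2-methyl-5-(prop-1-en-2-yl)-2-(triethylsilyloxy)cyclopentylidene]acetate
Conditions: Pd(OAc)2 (5 mol%), PPh3 (10 mol%), benzene, 60 °C
Reagents that add atoms: none
Why: Pd-catalysed 1,6-enyne cycloisomerisation (Alder-ene type) forms C18–C22 and, by β-hydride elimination into a methyl group, the isopropenyl group; the new C22 centre is expected anti to the OTES group of the propargylic quaternary carbon (1,3-induction), and the ester ends trans to C22.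

Step 6
Reactants: 7 the cyclopentylidene acetate
Product: 8 methyl 2-[(1R,2R,5R)-2-methyl-5-(prop-1-en-2-yl)-2-(triethylsilyloxy)cyclopentyl]acetate
Conditions: Cu(OAc)2·H2O (5 mol%), 1,2-bis(diphenylphosphino)benzene, (EtO)2MeSiH, t-BuOH, toluene, 0 °C to rt
Reagents that add atoms: none
Why: copper hydride 1,4-reduction touches only the enoate, and hydride should add to C18 from the face opposite the isopropenyl group and the C19 methyl, so the acetate arm ends cis to isopropenyl (the future cis ring fusion).

Step 7
Reactants: 8 the cyclopentyl acetate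
Product: 10 1-[(1R,2R,5R)-2-methyl-5-(prop-1-en-2-yl)-2-(triethylsilyloxy)cyclopentyl]but-3-en-2-one, via Weinreb amide 9 (not isolated)
Conditions: MeNH(OMe)·HCl, i-PrMgCl, THF, −20 °C; then CH2=CHMgBr, 0 °C; cold aq. HCl quench
Reagents that add atoms: vinylmagnesium bromide (C=C[Mg]Br)
Why: one-pot Weinreb ketone synthesis, in which the chelated tetrahedral intermediate prevents over-addition of the vinyl Grignard reagent.

Step 8
Reactants: 10 the vinyl ketone
Product: 11 (3R,3aR,7aR)-3,7-dimethyl-3-(triethylsilyloxy)-1,2,3,3a,4,7a-hexahydro-5H-inden-5-one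
Conditions: Grubbs II catalyst (5 mol%), CH2Cl2, 40 °C
Reagents that add atoms: none
Why: ring-closing metathesis between the vinyl ketone and the isopropenyl group closes the six-membered enone (C14=C23) with loss of ethene and without touching the stereocentres.

Step 9
Reactants: 11 the cis-hydrindenone
Product: 13 aldol adduct (ethyl 2-hydroxy-2-[3,7,7-trimethyl-5-oxo-3-(triethylsilyloxy)octahydroinden-6-yl]acetate), via lithium enolate 12 (not isolated)
Conditions: CuI, MeLi (2 equiv), Et2O, −20 to 0 °C; then ZnCl2, ethyl glyoxylate, −78 °C; aq. NH4Cl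
Reagents that add atoms: lithium dimethylcuprate ([Li+].C[Cu-]C); ethyl glyoxylate (CCOC(=O)C=O)
Why: Gilman conjugate addition makes C23 a gem-dimethyl quaternary carbon (no new stereocentre) and delivers the enolate regiospecifically at C14, where it is trapped by aldol addition; the two new centres are removed in the next two steps.

Step 10
Reactants: 13 aldol adduct
Product: 15 ethyl (2Z)-2-[3,7,7-trimethyl-5-oxo-3-(triethylsilyloxy)octahydroinden-6-ylidene]acetate, via mesylate 14 (not isolated)
Conditions: MsCl, Et3N, CH2Cl2, 0 °C; then DBU, rt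
Reagents that add atoms: none
Why: mesylation followed by E1cB elimination through the ketone enolate gives the exocyclic alkylidene, with the ester turned away from the gem-dimethyl carbon.

Step 11
Reactants: 15 the alkylidene ketone
Product: 16 cis-hydrindanone keto ester (H-14 cis to H-18 and H-22)
Conditions: H2 (1 atm), 10% Pd/C, EtOAc, rt
Reagents that add atoms: none
Why: heterogeneous syn-hydrogenation of the doubly activated alkene should deliver hydrogen to C14 from the convex face of the cis-hydrindanone (the face of H-18/H-22, the concave face being screened by C21 of the cyclopentane), which sets C14.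

Step 12
Reactants: 16 the hydrindanone keto ester
Product: 18 cycloheptanone keto ester (C15 ketone), via α-trimethylsilyl ketone 17 (not isolated)
Conditions: TMSCHN2, Sc(OTf)3 (10 mol%), CH2Cl2, −40 to 0 °C; then 1 M HCl, THF, 0 °C
Reagents that add atoms: (trimethylsilyl)diazomethane (C[Si](C)(C)C=[N+]=[N-])
Why: Lewis-acid-catalysed diazoalkane homologation (Tiffeneau–Demjanov-type ring expansion) in which the less substituted C17 migrates, so C16 is inserted between C15 and C17, the carbonyl stays next to C14, and C14 is not touched.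

Step 13
Reactants: 18 the cycloheptanone keto ester
Product: 20 C15 enol triflate (C15=C16), via potassium enolate 19 (not isolated)
Conditions: KHMDS (1.05 equiv), THF, −78 °C; then PhNTf2, −78 to 0 °C
Reagents that add atoms: N-phenylbis(trifluoromethanesulfonimide) (O=S(=O)(N(c1ccccc1)S(=O)(=O)C(F)(F)F)C(F)(F)F)
Why: kinetic deprotonation at the unhindered C16 methylene (C14 is a hindered methine next to a quaternary carbon) and O-triflation give the C15=C16 enol triflate regioselectively without epimerising C14.

Step 14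
Reactants: 20 the enol triflate
Product: 21 ethyl 2-[hydroazulen-7-yl]acetate with the C15 methyl and C15=C16 alkene
Conditions: Pd(PPh3)4 (5 mol%), MeZnCl, THF, 50 °C
Reagents that add atoms: methylzinc chloride (C[Zn]Cl)
Why: Negishi coupling of the alkenyl triflate installs the C15 methyl with the double bond fixed at C15=C16 and tolerates the ester.

Step 15
Reactants: 21 the ester
Product: 22 hydroazulenyl acetaldehyde (C12 aldehyde)
Conditions: DIBAL-H (1.1 equiv), CH2Cl2, −78 °C; Rochelle salt work-up
Reagents that add atoms: none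
Why: partial reduction of the ester stops at the aldehyde because the aluminium hemiacetal is stable at −78 °C.

Step 16
Reactants: 23 (5E)-geranylacetone
Product: 24 (5R,6R,9R)-5,6:9,10-diepoxy-6,10-dimethylundecan-2-one
Conditions: D-fructose-derived Shi ketone (30 mol%), Oxone, K2CO3, Bu4NHSO4, MeCN–dimethoxymethane–aq. buffer (pH 10.5), 0 °C
Reagents that add atoms: potassium peroxymonosulfate ([K+].[O-]S(=O)(=O)OO)
Why: Shi asymmetric epoxidation of both trisubstituted alkenes by the chiral dioxirane (spiro transition state), in which the D-fructose-derived ketone should give the R-configured oxirane carbons (C3, C6, C7) while the ketone is inert.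

Step 17
Reactants: 24 the diepoxy ketone; 22 the hydroazulenyl acetaldehyde
Product: 26 β-hydroxy ketone (C11–C12 bond formed), via lithium enolate 25 (not isolated)
Conditions: LDA (1.05 equiv), THF, −78 °C; then 22, −78 °C; aq. NH4Cl
Reagents that add atoms: none
Why: kinetic deprotonation of the methyl ketone occurs at the methyl group (C11), and aldol addition of this lithium enolate to the aldehyde forms the C11–C12 bond while the oxiranes are inert at −78 °C.

Step 18
Reactants: 26 the β-hydroxy ketone
Product: 28 (E)-C11=C12 enone, via mesylate 27 (not isolated)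
Conditions: MsCl, Et3N, CH2Cl2, 0 °C; then DBU, rt
Reagents that add atoms: none
Why: mesylation and E1cB elimination give the conjugated (E)-enone without opening the oxiranes.

Step 19
Reactants: 28 the enone
Product: 29 (Z)-C10 triethylsilyl enol ether (C10=C11)
Conditions: RhCl(PPh3)3 (2 mol%), Et3SiH, toluene, 50 °C
Reagents that add atoms: triethylsilane (CC[SiH](CC)CC)
Why: Rh-catalysed 1,4-hydrosilylation of an enone with a monohydrosilane gives the silyl enol ether regiospecifically at C10=C11 (mainly Z), leaving the isolated trisubstituted alkene and the oxiranes alone.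

Step 20
Reactants: 29 the diepoxy enol silane
Product: 31 oxepane-fused cyclohexanone (C10 ketone, C3 OTBS), via epoxonium triflate 30 (not isolated)
Conditions: TBSOTf (1.2 equiv), 2,6-di-tert-butyl-4-methylpyridine (2 equiv), CH2Cl2, −78 °C; aq. NaHCO3
Reagents that add atoms: tert-butyldimethylsilyl trifluoromethanesulfonate (CC(C)(C)[Si](C)(C)OS(=O)(=O)C(F)(F)F)
Why: TBSOTf silylates the terminal C2–C3 oxirane, whose tertiary carbon C2 is attacked by the oxygen of the C6–C7 oxirane to give epoxonium ion 30, and the enol silane carbon C11 then opens this ion at tertiary C6 with loss of the triethylsilyl group to leave the C10 ketone. The closest known reaction type is the Lewis-acid-triggered tandem oxa-/carbacyclisation of 1,5-diepoxides terminated by an enol silane (biomimetic polyepoxide cascade). The oxepane closes in the 7-endo mode (O7 onto C2) and the cyclohexanone in a 6-endo mode (C11 onto C6, anti to the oxonium oxygen) through a chair transition state. C3 and C7 keep the configurations set by the Shi epoxidation, C6 is inverted stereospecifically so that its methyl and H-7 end up trans across the ring fusion, and C11 takes the equatorial orientation from the chair arrangement of the (Z)-enol silane and, being α to the new ketone, from thermodynamics. The step needs endo (tertiary-carbon) opening in both events and C- rather than O-alkylation of the enol silane; this is secured by the fully substituted C2 and C6 carrying the positive charge and by the hindered base suppressing proton-initiated pathways. The remote C15=C16 alkene and the tertiary OTES group are spectators, and the C3 oxygen emerges already protected as its TBS ether.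

Step 21
Reactants: 31 the bicyclic ketone
Product: 32 C10 tertiary alcohol (axial OH, equatorial CH3)
Conditions: MeMgBr, CeCl3, THF, −78 to 0 °C
Reagents that add atoms: methylmagnesium bromide (C[Mg]Br)
Why: cerium-modified Grignard addition to the hindered ketone should occur equatorially, anti to the axial C6 methyl that blocks the axial trajectory, giving the axial C10 hydroxyl.

Step 22
Reactants: 32 the C15=C16 alkene
Product: 33 15,16-epoxide (bis-silyl ether of the target)
Conditions: mCPBA, NaHCO3, CH2Cl2, 0 °C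
Reagents that add atoms: 3-chloroperoxybenzoic acid (OOC(=O)c1cccc(Cl)c1)
Why: Prilezhaev epoxidation of the only alkene, expected on the face syn to the pseudo-axial C13 chain because the opposite face of C15 is blocked 1,3 by the pseudo-axial C23 methyl (as in α-cyclogeranyl-type cyclohexenes), which gives the epoxide cis to the side chain.

Step 23
Reactants: 33 the bis-silyl ether
Product: 34 CNP0216138.1 (target)
Conditions: TBAF, THF, rt to 40 °C
Reagents that add atoms: none
Why: fluoride-induced desilylation cleaves both the secondary TBS and the tertiary TES ether, while the epoxide and the tertiary alcohols are stable to these conditions.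

**Compound list**

1 | geraniol, (2E)-3,7-dimethylocta-2,6-dien-1-ol | OC/C=C(C)/CCC=C(C)C | starting material
2 | (2R,3R)-2,3-epoxygeraniol | OC[C@H]1O[C@]1(C)CCC=C(C)C | intermediate
3 | epoxygeranyl chloride, (2S,3R)-2-(chloromethyl)-3-methyl-3-(4-methylpent-3-en-1-yl)oxirane (same spatial arrangement as 2) | ClC[C@H]1O[C@]1(C)CCC=C(C)C | intermediate
4 | dilithium alkynyl alkoxide of (3R)-3,7-dimethyloct-6-en-1-yn-3-ol | [Li+].[Li+].[C-]#C[C@](C)([O-])CCC=C(C)C | intermediate
5 | methyl (4R)-4-hydroxy-4,8-dimethylnon-7-en-2-ynoate | COC(=O)C#C[C@](C)(O)CCC=C(C)C | intermediate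
6 | methyl (4R)-4,8-dimethyl-4-(triethylsilyloxy)non-7-en-2-ynoate | COC(=O)C#C[C@](C)(O[Si](CC)(CC)CC)CCC=C(C)C | intermediate
7 | methyl (2Z)-2-[(2R,5S)-2-methyl-5-(prop-1-en-2-yl)-2-(triethylsilyloxy)cyclopentylidene]acetate (isopropenyl trans to OTES) | COC(=O)/C=C1/[C@H](C(C)=C)CC[C@@]1(C)O[Si](CC)(CC)CC | intermediate
8 | methyl 2-[(1R,2R,5R)-2-methyl-5-(prop-1-en-2-yl)-2-(triethylsilyloxy)cyclopentyl]acetate (acetate arm cis to isopropenyl, both trans to OTES) | COC(=O)C[C@@H]1[C@H](C(C)=C)CC[C@@]1(C)O[Si](CC)(CC)CC | intermediate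
9 | Weinreb amide of 8 (N-methoxy-N-methyl amide) | CON(C)C(=O)C[C@@H]1[C@H](C(C)=C)CC[C@@]1(C)O[Si](CC)(CC)CC | intermediate
10 | 1-[(1R,2R,5R)-2-methyl-5-(prop-1-en-2-yl)-2-(triethylsilyloxy)cyclopentyl]but-3-en-2-one | C=CC(=O)C[C@@H]1[C@H](C(C)=C)CC[C@@]1(C)O[Si](CC)(CC)CC | intermediate
11 | (3R,3aR,7aR)-3,7-dimethyl-3-(triethylsilyloxy)-1,2,3,3a,4,7a-hexahydro-5H-inden-5-one (cis-fused) | O=C1C=C(C)[C@@H]2CC[C@@](C)(O[Si](CC)(CC)CC)[C@@H]2C1 | intermediate
12 | lithium enolate (C14=C15–OLi) of the 7,7-dimethyl cis-hydrindanone | [Li+].[O-]C1=CC(C)(C)[C@@H]2CC[C@@](C)(O[Si](CC)(CC)CC)[C@@H]2C1 | intermediate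
13 | ethyl 2-hydroxy-2-[3,7,7-trimethyl-5-oxo-3-(triethylsilyloxy)octahydroinden-6-yl]acetate (cis-fused; mixture at C14 and C13) | CCOC(=O)C(O)C1C(C)(C)[C@@H]2CC[C@@](C)(O[Si](CC)(CC)CC)[C@@H]2CC1=O | intermediate
14 | methanesulfonate of 13 | CCOC(=O)C(OS(C)(=O)=O)C1C(C)(C)[C@@H]2CC[C@@](C)(O[Si](CC)(CC)CC)[C@@H]2CC1=O | intermediate
15 | ethyl (2Z)-2-[3,7,7-trimethyl-5-oxo-3-(triethylsilyloxy)octahydroinden-6-ylidene]acetate (cis-fused) | CCOC(=O)/C=C1/C(C)(C)[C@@H]2CC[C@@](C)(O[Si](CC)(CC)CC)[C@@H]2CC1=O | intermediate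
16 | ethyl 2-[3,7,7-trimethyl-5-oxo-3-(triethylsilyloxy)octahydroinden-6-yl]acetate (H-14, H-18 and H-22 all cis; OTES cis to them) | CCOC(=O)C[C@@H]1C(C)(C)[C@@H]2CC[C@@](C)(O[Si](CC)(CC)CC)[C@@H]2CC1=O | intermediate
17 | α-trimethylsilyl cycloheptanone (SiMe3 on C16) | CCOC(=O)C[C@@H]1C(C)(C)[C@@H]2CC[C@@](C)(O[Si](CC)(CC)CC)[C@@H]2CC([Si](C)(C)C)C1=O | intermediate
18 | ethyl 2-[3,8,8-trimethyl-6-oxo-3-(triethylsilyloxy)decahydroazulen-7-yl]acetate (cis-fused; H-14 cis to H-18/H-22) | CCOC(=O)C[C@@H]1C(C)(C)[C@@H]2CC[C@@](C)(O[Si](CC)(CC)CC)[C@@H]2CCC1=O | intermediate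
19 | potassium enolate of 18 (C15=C16, O on C15) | [K+].CCOC(=O)C[C@@H]1C(C)(C)[C@@H]2CC[C@@](C)(O[Si](CC)(CC)CC)[C@@H]2CC=C1[O-] | intermediate
20 | C15 enol triflate of 18 (C15=C16) | CCOC(=O)C[C@@H]1C(C)(C)[C@@H]2CC[C@@](C)(O[Si](CC)(CC)CC)[C@@H]2CC=C1OS(=O)(=O)C(F)(F)F | intermediate
21 | ethyl 2-[3,6,8,8-tetramethyl-3-(triethylsilyloxy)-1,2,3,3a,4,7,8,8a-octahydroazulen-7-yl]acetate (cis-fused) | CCOC(=O)C[C@@H]1C(C)(C)[C@@H]2CC[C@@](C)(O[Si](CC)(CC)CC)[C@@H]2CC=C1C | intermediate
22 | 2-[3,6,8,8-tetramethyl-3-(triethylsilyloxy)-1,2,3,3a,4,7,8,8a-octahydroazulen-7-yl]acetaldehyde (cis-fused; C12 aldehyde) | O=CC[C@@H]1C(C)(C)[C@@H]2CC[C@@](C)(O[Si](CC)(CC)CC)[C@@H]2CC=C1C | intermediate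
23 | (5E)-geranylacetone, (5E)-6,10-dimethylundeca-5,9-dien-2-one | CC(=O)CC/C=C(\C)CCC=C(C)C | starting material
24 | (5R,6R,9R)-5,6:9,10-diepoxy-6,10-dimethylundecan-2-one | CC(=O)CC[C@H]1O[C@]1(C)CC[C@H]2OC2(C)C | intermediate
25 | lithium enolate of 24 at the methyl terminus (C11) | [Li+].C=C([O-])CC[C@H]1O[C@]1(C)CC[C@H]2OC2(C)C | intermediate
26 | β-hydroxy ketone: C10 ketone, C12 carbinol (mixture), 2,3:6,7-diepoxide, hydroazulene with C19 OTES and C15=C16 | CC1(C)O[C@@H]1CC[C@@]2(C)O[C@@H]2CCC(=O)CC(O)C[C@@H]3C(C)(C)[C@@H]4CC[C@@](C)(O[Si](CC)(CC)CC)[C@@H]4CC=C3C | intermediate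
27 | methanesulfonate of 26 | CC1(C)O[C@@H]1CC[C@@]2(C)O[C@@H]2CCC(=O)CC(OS(C)(=O)=O)C[C@@H]3C(C)(C)[C@@H]4CC[C@@](C)(O[Si](CC)(CC)CC)[C@@H]4CC=C3C | intermediate
28 | (E)-C11=C12 enone of the diepoxide | CC1(C)O[C@@H]1CC[C@@]2(C)O[C@@H]2CCC(=O)/C=C/C[C@@H]3C(C)(C)[C@@H]4CC[C@@](C)(O[Si](CC)(CC)CC)[C@@H]4CC=C3C | intermediate
29 | (Z)-C10 triethylsilyl enol ether (C10=C11) of the diepoxide | CC1(C)O[C@@H]1CC[C@@]2(C)O[C@@H]2CC/C(O[Si](CC)(CC)CC)=C/CC[C@@H]3C(C)(C)[C@@H]4CC[C@@](C)(O[Si](CC)(CC)CC)[C@@H]4CC=C3C | intermediate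
30 | bicyclic epoxonium triflate (O+ bonded to C2, C6 and C7; C3 OTBS) | CC1(C)[O+]2[C@H](CC/C(O[Si](CC)(CC)CC)=C/CC[C@@H]3C(C)(C)[C@@H]4CC[C@@](C)(O[Si](CC)(CC)CC)[C@@H]4CC=C3C)[C@@]2(C)CC[C@H]1O[Si](C)(C)C(C)(C)C.[O-]S(=O)(=O)C(F)(F)F | intermediate
31 | trans-fused oxepane–cyclohexanone: C10 ketone, C3 OTBS, C11 equatorial CH2CH2-hydroazulene (C19 OTES, C15=C16) | CC1(C)O[C@@H]2CCC(=O)[C@H](CC[C@@H]3C(C)(C)[C@@H]4CC[C@@](C)(O[Si](CC)(CC)CC)[C@@H]4CC=C3C)[C@@]2(C)CC[C@H]1O[Si](C)(C)C(C)(C)C | intermediate
32 | C10 tertiary alcohol (axial OH), C3 OTBS, C19 OTES, C15=C16 | CC1(C)O[C@@H]2CC[C@](C)(O)[C@H](CC[C@@H]3C(C)(C)[C@@H]4CC[C@@](C)(O[Si](CC)(CC)CC)[C@@H]4CC=C3C)[C@@]2(C)CC[C@H]1O[Si](C)(C)C(C)(C)C | intermediate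
33 | 15,16-epoxide (cis to the C13 chain), C3 OTBS, C19 OTES | CC1(C)O[C@@H]2CC[C@](C)(O)[C@H](CC[C@@H]3C(C)(C)[C@@H]4CC[C@@](C)(O[Si](CC)(CC)CC)[C@@H]4C[C@@H]4O[C@@]43C)[C@@]2(C)CC[C@H]1O[Si](C)(C)C(C)(C)C | intermediate
34 | CNP0216138.1, (3R,6R,7R,10S,11R,14R,15R,16S,18R,19R,22R) in the numbering above | CC1(C)O[C@@H]2CC[C@](C)(O)[C@H](CC[C@@H]3C(C)(C)[C@@H]4CC[C@@](C)(O)[C@@H]4C[C@@H]4O[C@@]43C)[C@@]2(C)CC[C@H]1O | target

**Step count and risk**

Total steps: 23. Longest linear sequence: 22 (steps 1–15 and 17–23, from geraniol); step 16 is the one-step side branch.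

Steps most likely to fail:

1. Step 20. The epoxonium ion may collapse (elimination or capture by triflate) before the C6–C11 bond forms, or the enol silane may be protodesilylated, on the fully elaborated substrate. Fallback, from 24 back to 31: the cascade is moved ahead of the fragment union. Ketone 24 is converted (LDA, TBSCl, THF–DMPU, −78 °C) into the kinetic silyl enol ether F1. Under the same TBSOTf/hindered-pyridine conditions this simplest substrate should give the bicyclic 3-O-TBS ketone F2, which lacks the C11 substituent. IBX dehydrogenation can only go towards C8–C9 (C6 is quaternary) and should give the enone F3, whose only enolisable position is C11. Its lithium enolate (LDA, −78 °C) is added to aldehyde 22 to give the aldol adduct F4, which is dehydrated (MsCl, Et3N; DBU) to the cross-conjugated dienone F5. Copper hydride conjugate reduction of both enone double bonds (the C15=C16 alkene is inert), with thermodynamic protonation at C11, returns 31.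

2. Step 11. Hydrogen may be delivered to the wrong face of the C13=C14 alkylidene (poor discrimination between convex and concave faces), giving the C14 epimer. Fallback, from 11 back to 16: the enolate 12 is generated as in step 9 and alkylated directly with ethyl iodoacetate (HMPA, −78 to −20 °C). Here the carbon electrophile, not hydrogen, enters from the more accessible face, so C14 has the opposite configuration to that from the aldol–dehydration–hydrogenation sequence whichever face is preferred. Compound 16 is reached in one operation and no new compound is made (F0).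

3. Step 22. The peracid may attack the wrong face of the C15=C16 alkene. Fallback, from 32 back to 33: NBS in THF–water at 0 °C should give the bromohydrin F6 (bromonium ion on the face the peracid prefers, water opening at tertiary C15 from the other face). K2CO3 in methanol then closes the epoxide on the face opposite to that of direct epoxidation, giving 33.

**Further compounds**

F1 | step 20 | tert-butyldimethylsilyl enol ether of 24 at the methyl terminus | C=C(O[Si](C)(C)C(C)(C)C)CC[C@H]1O[C@]1(C)CC[C@H]2OC2(C)C
F2 | step 20 | trans-fused oxepane–cyclohexanone with C3 OTBS and unsubstituted C11 | CC1(C)O[C@@H]2CCC(=O)C[C@@]2(C)CC[C@H]1O[Si](C)(C)C(C)(C)C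
F3 | step 20 | C8=C9 enone of F2 | CC1(C)O[C@@H]2C=CC(=O)C[C@@]2(C)CC[C@H]1O[Si](C)(C)C(C)(C)C
F4 | step 20 | C11 aldol adduct of F3 with 22 (mixture at C11 and C12) | CC1(C)O[C@@H]2C=CC(=O)C(C(O)C[C@@H]3C(C)(C)[C@@H]4CC[C@@](C)(O[Si](CC)(CC)CC)[C@@H]4CC=C3C)[C@@]2(C)CC[C@H]1O[Si](C)(C)C(C)(C)C
F5 | step 20 | cross-conjugated dienone (C8=C9 and C11=C12) | CC1(C)O[C@@H]2C=CC(=O)C(=CC[C@@H]3C(C)(C)[C@@H]4CC[C@@](C)(O[Si](CC)(CC)CC)[C@@H]4CC=C3C)[C@@]2(C)CC[C@H]1O[Si](C)(C)C(C)(C)C
F0 | step 11 | none | none
F6 | step 22 | bromohydrin of 32 (C15 OH cis to the C13 chain, C16 Br trans) | CC1(C)O[C@@H]2CC[C@](C)(O)[C@H](CC[C@@H]3C(C)(C)[C@@H]4CC[C@@](C)(O[Si](CC)(CC)CC)[C@@H]4C[C@@H](Br)[C@]3(C)O)[C@@]2(C)CC[C@H]1O[Si](C)(C)C(C)(C)C
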